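Daucane numbering is used (cyclopentane C1–C5; cycloheptene C1, C5–C10; C14 on C8, C15 on C1). Everything rests on cutting the cyclopentane at C1–C2 and C4–C5: this exposes the aldol retron O4–C4–C5–C6=O and a hidden mirror plane through C6 that makes the methyl-bearing carbons C8 and C1 equivalent. The key step joins achiral 3,6-dimethylcyclohepta-2,6-dienone with the zinc homoenolate of 2-methylpentan-3-one (from a cyclopropanol): copper-catalysed enantioselective conjugate addition to one enone arm creates quaternary C1, and the C5 enolate then closes the ring by aldol addition to the C4 ketone, setting C1, C4 and C5 in one operation.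

Key step: step 5

Assumption: 1,1,3,3-tetrabromopropan-2-one is taken as a commercial reagent; bicyclic compounds are named on the daucane skeleton with CIP descriptors.

Step 1
Reactants: 1 2,5-dimethylfuran; 2 1,1,3,3-tetrabromopropan-2-one
Product: 4 (1R,5S)-1,5-dimethyl-8-oxabicyclo[3.2.1]oct-6-en-3-one (meso), via dibromo cycloadduct 3 (not isolated)
Conditions: Zn/Cu couple, THF, −10 °C to rt; then Zn/Cu couple, NH4Cl, MeOH, rt
Reagents that add atoms: none
Why: Zinc reduction of 2 gives a dibromo-oxyallyl species whose [4+3] cycloaddition across the 2,5-positions of the furan builds the seven-membered carbocycle with both methyl groups at the bridgeheads, zinc then removes the two bromines, and the ether bridge forces the meso arrangement, so no selectivity is needed.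

Step 2
Reactants: 4 (1R,5S)-1,5-dimethyl-8-oxabicyclo[3.2.1]oct-6-en-3-one
Product: 5 1,5-dimethyl-8-oxabicyclo[3.2.1]octan-3-one (meso)
Conditions: H2 (1 atm), Pd/C, EtOAc, rt
Reagents that add atoms: none
Why: Heterogeneous catalytic hydrogenation saturates the strained cis-alkene while ketone and ether stay untouched, and the product remains meso.

Step 3
Reactants: 5 1,5-dimethyl-8-oxabicyclo[3.2.1]octan-3-one
Product: 7 3,6-dimethylcyclohepta-2,6-dien-1-one, via hydroxy enone 6 (not isolated)
Conditions: p-TsOH·H2O (cat.), toluene, reflux, Dean–Stark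
Reagents that add atoms: none
Why: Acid-catalysed double β-elimination (retro-oxa-Michael opening of the bridging ether through the enol, then dehydration of the tertiary hydroxy enone) is driven by removal of water and by conjugation, and the cross-conjugated dienone formed has no stereocentre.

Step 4
Reactants: 8 methyl 2-methylpropanoate
Product: 9 1-(propan-2-yl)cyclopropan-1-ol
Conditions: EtMgBr (2.5 equiv), Ti(OiPr)4 (20 mol %), Et2O, 0 °C to rt
Reagents that add atoms: ethylmagnesium bromide, CC[Mg]Br
Why: Kulinkovich cyclopropanation, in which the titanacyclopropane formed from EtMgBr and Ti(OiPr)4 adds twice to the ester carbonyl as a 1,2-dicarbanion equivalent; no stereocentre is formed.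

Step 5
Reactants: 7 3,6-dimethylcyclohepta-2,6-dien-1-one; 9 1-(propan-2-yl)cyclopropan-1-ol
Product: 12 (1S,4R,5R)-4-hydroxydauc-7-en-6-one, via zinc homoenolate 10 (not isolated), via zinc dienolate 11 (not isolated)
Conditions: 9 (2.2 equiv), ZnEt2 (1.1 equiv), toluene, 0 °C to rt; then 7 (1.0 equiv), Cu(OTf)2 (5 mol %), chiral sulfonate-bearing imidazolinium salt (carbene precursor, 6 mol %), −30 °C, then 40 °C; aq. NH4Cl
Reagents that add atoms: none
Why: Proposed new method: ZnEt2 converts 9 into the zinc cyclopropoxide, whose strain-driven ring opening gives homoenolate 10; transfer to the chiral catalyst formed from Cu(OTf)2 and the carbene ligand and conjugate addition to one of the two homotopic enone arms of 7 forms the C1–C2 bond and the quaternary centre, and the C5 zinc dienolate 11 then adds to the pendant C4 ketone (C4–C5 bond). The closest known reaction types are the copper-catalysed enantioselective conjugate addition of dialkylzinc reagents to β-methyl cycloalkenones, the conjugate addition–aldol cyclisation of zinc enolates onto tethered ketones, and the ring opening of cyclopropanols to zinc homoenolates that add to enones. The cyclopentane, the only ring formed, closes by a 5-(enolexo)-exo-trig aldol addition. C1 is set by the catalyst (choice of enone face in the mirror-symmetric dienone), C4 by the zinc chelate between O4 and O6, which places the hydroxyl cis to C6, and C5 by equilibration: the closure is kinetically biased to the cis-fused aldolate, but tertiary zinc aldolates revert, and the warm stage should funnel the mixture to the chelated trans-fused isomer with H5 and the isopropyl group both anti to the C15 methyl. The step needs mono-addition and a regiodefined enolate, and the substrate secures both, because the enolate formed by the first addition is no longer an acceptor and is generated only at C5.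

Step 6
Reactants: 12 (1S,4R,5R)-4-hydroxydauc-7-en-6-one
Product: 13 (1R,4R,5R)-4-hydroxydauca-7,9-dien-6-one
Conditions: chloranil, t-BuOH, reflux
Reagents that add atoms: none
Why: Quinone dehydrogenation through the extended dienol (the reaction that turns 4-en-3-ones into 4,6-dien-3-ones) removes hydride from C10 and gives the linear 7,9-dienone, the cross-conjugated alternative being impossible because C1 bears no hydrogen; no stereocentre is touched (the C1 descriptor changes through CIP priorities only).

Step 7
Reactants: 13 (1R,4R,5R)-4-hydroxydauca-7,9-dien-6-one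
Product: 14 (1S,4R,5R,9R,10S)-9,10-epoxy-4-hydroxydauc-7-en-6-one
Conditions: mCPBA, NaHCO3, CH2Cl2, 0 °C
Reagents that add atoms: meta-chloroperoxybenzoic acid, OOC(=O)c1cccc(Cl)c1
Why: Prilezhaev epoxidation takes place at the electron-richer γ,δ-alkene of the dienone and from the face anti to the axial C15 methyl on the neighbouring quaternary C1, which sets the C10–O bond cis to C2 as the target requires.

Step 8
Reactants: 14 (1S,4R,5R,9R,10S)-9,10-epoxy-4-hydroxydauc-7-en-6-one
Product: 15 (1S,4R,5R,10R)-4,10-dihydroxydauc-8-en-6-one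
Conditions: SmI2 (2.5 equiv), THF–MeOH, −78 °C
Reagents that add atoms: none
Why: SmI2 reduction of the vinylogous epoxy ketone gives a samarium dienolate with cleavage of the allylic C9–O bond, and kinetic protonation at C7 by MeOH gives the β,γ-unsaturated ketone with the C8=C9 alkene; the C10–O bond is not broken, so C10 keeps its configuration.

Step 9
Reactants: 15 (1S,4R,5R,10R)-4,10-dihydroxydauc-8-en-6-one
Product: 16 (1S,4R,5S,6S,10R)-dauc-8-ene-4,6,10-triol
Conditions: Me4NBH(OAc)3, MeCN–AcOH (1:1), −30 °C
Reagents that add atoms: none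
Why: Evans–Saksena reduction, in which the borohydride exchanges an acetate for the tertiary C4 hydroxyl and delivers hydride intramolecularly to the face of the C6 carbonyl syn to O4, giving the 4,6-anti diol (6S), while the weakly acidic medium leaves the β,γ-alkene in place.

Step 10
Reactants: 16 (1S,4R,5S,6S,10R)-dauc-8-ene-4,6,10-triol; 17 (2Z)-2-methylbut-2-enoic acid (angelic acid)
Product: 19 (1S,4R,5S,6S,10R)-4-hydroxydauc-8-ene-6,10-diyl bis[(2Z)-2-methylbut-2-enoate], via mixed anhydride 18 (not isolated)
Conditions: 17 (2.6 equiv), 2,4,6-Cl3C6H2COCl (2.6 equiv), Et3N (5.5 equiv), toluene, rt; then 16 (1.0 equiv), toluene, 80 °C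
Reagents that add atoms: (2Z)-2-methylbut-2-enoic acid (second equivalent of 17, which supplies the second angeloyl group), C/C=C(/C)C(=O)O
Why: Yamaguchi-type esterification without a nucleophilic catalyst, in which each of the two secondary hydroxyls (C6 and C10) takes one angeloyl group from its own molecule of mixed anhydride 18, so that two molecules of 17 are consumed per molecule of 16, while the hindered tertiary C4 hydroxyl stays free and the absence of DMAP should keep the Z geometry of both angelates; no stereocentre is affected.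

Compound list
1 | 2,5-dimethylfuran | Cc1ccc(C)o1 | starting material
2 | 1,1,3,3-tetrabromopropan-2-one | BrC(Br)C(=O)C(Br)Br | starting material
3 | 2,4-dibromo-1,5-dimethyl-8-oxabicyclo[3.2.1]oct-6-en-3-one (bromide epimers, not isolated) | C[C@]12C(Br)C(=O)C(Br)[C@](C)(O1)C=C2 | intermediate
4 | (1R,5S)-1,5-dimethyl-8-oxabicyclo[3.2.1]oct-6-en-3-one (meso) | C[C@]12CC(=O)C[C@](C)(O1)C=C2 | intermediate
5 | 1,5-dimethyl-8-oxabicyclo[3.2.1]octan-3-one (meso) | C[C@]12CC(=O)C[C@](C)(O1)CC2 | intermediate
6 | 6-hydroxy-3,6-dimethylcyclohept-2-en-1-one (racemic, not isolated) | CC1=CC(=O)CC(C)(O)CC1 | intermediate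
7 | 3,6-dimethylcyclohepta-2,6-dien-1-one | CC1=CC(=O)C=C(C)CC1 | intermediate
8 | methyl 2-methylpropanoate | COC(=O)C(C)C | starting material
9 | 1-(propan-2-yl)cyclopropan-1-ol | CC(C)C1(O)CC1 | intermediate
10 | bis(4-methyl-3-oxopentyl)zinc (not isolated) | CC(C)C(=O)CC[Zn]CCC(=O)C(C)C | intermediate
11 | zinc dienolate (O–Zn at C1, C1=C7) of (6S)-3,6-dimethyl-6-(4-methyl-3-oxopentyl)cyclohept-2-en-1-one (not isolated) | CC1=CC(O[Zn]CCC(=O)C(C)C)=C[C@](C)(CCC(=O)C(C)C)CC1 | intermediate
12 | (1S,4R,5R)-4-hydroxydauc-7-en-6-one (trans ring fusion; 4-OH cis to the C15 methyl and to C6) | O=C1C=C(C)CC[C@@]2(C)CC[C@@](O)(C(C)C)[C@H]12 | intermediate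
13 | (1R,4R,5R)-4-hydroxydauca-7,9-dien-6-one | O=C1C=C(C)C=C[C@@]2(C)CC[C@@](O)(C(C)C)[C@H]12 | intermediate
14 | (1S,4R,5R,9R,10S)-9,10-epoxy-4-hydroxydauc-7-en-6-one (epoxide anti to the C15 methyl) | O=C1C=C(C)[C@H]3O[C@H]3[C@@]2(C)CC[C@@](O)(C(C)C)[C@H]12 | intermediate
15 | (1S,4R,5R,10R)-4,10-dihydroxydauc-8-en-6-one | O=C1CC(C)=C[C@@H](O)[C@@]2(C)CC[C@@](O)(C(C)C)[C@H]12 | intermediate
16 | (1S,4R,5S,6S,10R)-dauc-8-ene-4,6,10-triol | O[C@H]1CC(C)=C[C@@H](O)[C@@]2(C)CC[C@@](O)(C(C)C)[C@H]12 | intermediate
17 | (2Z)-2-methylbut-2-enoic acid (angelic acid) | C/C=C(/C)C(=O)O | starting material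
18 | (2Z)-2-methylbut-2-enoic 2,4,6-trichlorobenzoic anhydride (not isolated) | C/C=C(/C)C(=O)OC(=O)c1c(Cl)cc(Cl)cc1Cl | intermediate
19 | (1S,4R,5S,6S,10R)-4-hydroxydauc-8-ene-6,10-diyl bis[(2Z)-2-methylbut-2-enoate] | C/C=C(/C)C(=O)O[C@H]1CC(C)=C[C@@H](OC(=O)/C(C)=C\C)[C@@]2(C)CC[C@@](O)(C(C)C)[C@H]12 | target

Total step count: 10. Longest linear sequence: 9 steps (steps 1–3 and 5–10; step 4 is a one-step branch).

Steps most likely to fail

Step 5. The ketone homoenolate may transfer too slowly to the hindered β-carbon (with ethyl transfer or homoenolate decomposition competing), and the aldolate may stay in the kinetically favoured cis-fused form instead of relaxing to the trans-fused one. The fallback closes the same ring by acylation and builds C4 afterwards; it sets out from 7 and comes back at 12. Conjugate addition to 7 under the same Cu(OTf)2/chiral carbene conditions of bis(3-ethoxy-3-oxopropyl)zinc F1 (made in the flask from [(1-ethoxycyclopropyl)oxy]trimethylsilane and ZnCl2) should give ethyl 3-[(1S)-1,5-dimethyl-3-oxocyclohept-4-en-1-yl]propanoate F2. KOtBu in THF then closes the cyclopentane by Dieckmann-type C-acylation at C5 to the enolised β-diketone (3aS)-3a,6-dimethyl-2,3,3a,4,5,8a-hexahydroazulene-1,8-dione F3, a thermodynamic sink with no ring-fusion stereocentre. TBSOTf/Et3N silylates the enol oxygen on C6 to the dienol ether (3aS)-8-[(tert-butyldimethylsilyl)oxy]-3a,6-dimethyl-2,3,4,5-tetrahydroazulen-1(3aH)-one F4. The organocerium reagent from iPrMgCl and CeCl3 adds to the C4 carbonyl anti to the C15 methyl to give (1S,4R)-6-[(tert-butyldimethylsilyl)oxy]dauca-5,7-dien-4-ol F5. Buffered TBAF/AcOH releases the ketone, and C5 should settle by enolisation in the hydrogen-bonded trans-fused 12, which with C4 fixed is favoured over its C5 epimer.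

Step 6. The tertiary ketol may undergo retro-aldol cleavage or dehydration under the hot quinone conditions before hydride abstraction occurs. The fallback runs from 12 to 13 at room temperature by a palladium-mediated route: TMSOTf/Et3N should give the extended dienol ether (1R,4R,5S)-4,6-bis(trimethylsilyloxy)dauca-6,8-diene F6, which also masks the tertiary hydroxyl; Pd(OAc)2 in MeCN (Saegusa–Ito oxidation) then removes hydrogen from C9 and C10, and dilute acid work-up cleaves the remaining silyl ether to return 13.

Step 8. The samarium dienolate may be protonated at C9 instead of C7 (giving the conjugated enone), or the ketone may be reduced further. The fallback sets out from 13, bypasses the epoxide, and comes back at 15: copper-catalysed 1,6-conjugate borylation (B2pin2, CuCl, PPh3, NaOtBu, MeOH, THF) should place boron on C10 anti to the C15 methyl with protonation at C7, giving (1R,4R,5R,10R)-4-hydroxy-10-(4,4,5,5-tetramethyl-1,3,2-dioxaborolan-2-yl)dauc-8-en-6-one F7; oxidation with NaBO3·4H2O, which proceeds with retention at carbon, returns the route at 15.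

Further compounds
F1 | step 5 | bis(3-ethoxy-3-oxopropyl)zinc | CCOC(=O)CC[Zn]CCC(=O)OCC
F2 | step 5 | ethyl 3-[(1S)-1,5-dimethyl-3-oxocyclohept-4-en-1-yl]propanoate | CCOC(=O)CC[C@]1(C)CCC(C)=CC(=O)C1
F3 | step 5 | (3aS)-3a,6-dimethyl-2,3,3a,4,5,8a-hexahydroazulene-1,8-dione (enolised; C8a not fixed) | O=C1C=C(C)CC[C@@]2(C)CCC(=O)C12
F4 | step 5 | (3aS)-8-[(tert-butyldimethylsilyl)oxy]-3a,6-dimethyl-2,3,4,5-tetrahydroazulen-1(3aH)-one | CC1=CC(O[Si](C)(C)C(C)(C)C)=C2C(=O)CC[C@]2(C)CC1
F5 | step 5 | (1S,4R)-6-[(tert-butyldimethylsilyl)oxy]dauca-5,7-dien-4-ol | CC1=CC(O[Si](C)(C)C(C)(C)C)=C2[C@](O)(C(C)C)CC[C@]2(C)CC1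
F6 | step 6 | (1R,4R,5S)-4,6-bis(trimethylsilyloxy)dauca-6,8-diene | CC1=CC[C@@]2(C)CC[C@@](O[Si](C)(C)C)(C(C)C)[C@@H]2C(O[Si](C)(C)C)=C1
F7 | step 8 | (1R,4R,5R,10R)-4-hydroxy-10-(4,4,5,5-tetramethyl-1,3,2-dioxaborolan-2-yl)dauc-8-en-6-one | O=C1CC(C)=C[C@@H](B2OC(C)(C)C(C)(C)O2)[C@@]3(C)CC[C@@](O)(C(C)C)[C@H]13
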